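**Retrosynthetic overview**

- The strategy rests on ring B (C1 carries the CH2 to the lactone): C3–OMe, C4–OH and the C5 carbon side chain are contiguous, so a C4≡C5 aryne flanked by the C3 methoxy group can take carbon at C5 and a masked oxygen (acetyl) at C4 in one operation.
- Late stage: the 1,3-diol side chain comes from an anti aldol of the ring B arylacetate with O-benzylvanillin followed by ester reduction; the C4 phenol comes from Baeyer–Villiger oxidation of the C4 acetyl group; three benzyl ethers are removed last.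
- Key disconnection: the C5–CH2CO2Me and C4–C(O)CH3 bonds, made by CsF-triggered insertion of the ring B aryne into the C–C bond of methyl acetoacetate on the finished trans lactone.
- The aryne precursor lactone comes from Evans alkylation of a succinate imide with the ring B benzyl bromide, reductive cleavage and lactonization, then trans α-benzylation with the ring A bromide. The ring B o-silylaryl triflate comes from 3-hydroxy-5-methoxybenzaldehyde by carbamate-directed ortho-silylation.
- Ring order: the three benzene rings are purchased; the γ-lactone is the only ring built (step 9); the four-membered ring of the key step is transient.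

Key step: step 13

Assumption (remark on the chemistry): in step 16 the enolate formed with (−)-Ipc2BOTf is assumed to attack the aldehyde face that leads to the (2S,3R) anti adduct; if a model aldol (methyl phenylacetate, benzaldehyde) shows the opposite sense, (+)-Ipc2BOTf is used instead with no other change.

**Route**

Step 1
Reactants: 1 3-hydroxy-5-methoxybenzaldehyde
Product: 2 3-formyl-5-methoxyphenyl N-isopropylcarbamate
Conditions: i-PrNCO, Et3N (cat.), CH2Cl2, rt
Reagents that add atoms: isopropyl isocyanate, CC(C)N=C=O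
Why: Base-catalysed carbamoylation of the phenol installs the N-isopropyl carbamate, which later directs ortho-metalation and can be removed under mild conditions; the aldehyde is inert to the isocyanate.

Step 2
Reactants: 2 3-formyl-5-methoxyphenyl N-isopropylcarbamate
Product: 3 3-(hydroxymethyl)-5-methoxyphenyl N-isopropylcarbamate
Conditions: NaBH4, THF/MeOH, 0 °C
Reagents that add atoms: none
Why: Borohydride reduction of the aldehyde is fast at 0 °C, where the aryl carbamate should survive.

Step 3
Reactants: 3 3-(hydroxymethyl)-5-methoxyphenyl N-isopropylcarbamate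
Product: 6 5-{[(tert-butyldimethylsilyl)oxy]methyl}-3-methoxy-2-(trimethylsilyl)phenyl N-isopropylcarbamate, via bis-silylated carbamate 4 (not isolated), via C-silylated N-silyl carbamate 5 (not isolated)
Conditions: TBSOTf (2.2 equiv), TMEDA, Et2O, 0 °C to rt; n-BuLi, TMEDA, −78 °C; TMSCl, −78 °C to rt; aq. NaHSO4 work-up
Reagents that add atoms: tert-butyldimethylsilyl triflate, CC(C)(C)[Si](C)(C)OS(=O)(=O)C(F)(F)F; chlorotrimethylsilane, C[Si](C)(C)Cl
Why: Both acidic protons are capped in situ as TBS derivatives, then directed ortho-metalation occurs at the only C–H flanked by two oxygen directing groups (carbamate and OMe) and TMSCl traps the aryllithium; the labile N–Si bond is hydrolysed on work-up while the O–TBS ether stays.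

Step 4
Reactants: 6 5-{[(tert-butyldimethylsilyl)oxy]methyl}-3-methoxy-2-(trimethylsilyl)phenyl N-isopropylcarbamate
Product: 8 5-{[(tert-butyldimethylsilyl)oxy]methyl}-3-methoxy-2-(trimethylsilyl)phenyl trifluoromethanesulfonate, via silylphenol 7 (not isolated)
Conditions: Et2NH, DBU, MeCN, 40 °C; then PhNTf2, rt
Reagents that add atoms: N-phenylbis(trifluoromethanesulfonimide), O=S(=O)(N(c1ccccc1)S(=O)(=O)C(F)(F)F)C(F)(F)F
Why: The N-monosubstituted aryl carbamate is cleaved by mild base (E1cB loss of isopropyl isocyanate, captured by Et2NH as a urea) and the freed o-silylphenoxide is triflated in the same flask, the usual end of the carbamate route to o-silylaryl triflates.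

Step 5
Reactants: 8 5-{[(tert-butyldimethylsilyl)oxy]methyl}-3-methoxy-2-(trimethylsilyl)phenyl trifluoromethanesulfonate
Product: 9 5-(hydroxymethyl)-3-methoxy-2-(trimethylsilyl)phenyl trifluoromethanesulfonate
Conditions: CSA (cat.), MeOH/CH2Cl2, 0 °C to rt
Reagents that add atoms: none
Why: Acid-catalysed methanolysis removes the primary silyl ether; fluoride is avoided because it would unmask the aryne, and the aryl–Si bond, deactivated by the adjacent triflate, should resist protodesilylation under catalytic acid.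

Step 6
Reactants: 9 5-(hydroxymethyl)-3-methoxy-2-(trimethylsilyl)phenyl trifluoromethanesulfonate
Product: 10 5-(bromomethyl)-3-methoxy-2-(trimethylsilyl)phenyl trifluoromethanesulfonate
Conditions: CBr4, PPh3, CH2Cl2, 0 °C
Reagents that add atoms: carbon tetrabromide, BrC(Br)(Br)Br
Why: The Appel reaction converts the benzylic alcohol to the bromide under neutral conditions that spare the aryl–Si and aryl–OTf bonds.

Step 7
Reactants: 11 4-(tert-butoxy)-4-oxobutanoic acid (mono-tert-butyl succinate); 12 (R)-4-benzyloxazolidin-2-one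
Product: 14 (R)-4-benzyl-3-[4-(tert-butoxy)-4-oxobutanoyl]oxazolidin-2-one, via mixed anhydride 13 (not isolated)
Conditions: t-BuCOCl, Et3N, THF, −20 °C; then 12, LiCl, rt
Reagents that add atoms: none
Why: N-Acylation of the oxazolidinone through the pivalic mixed anhydride is the standard way to load an Evans auxiliary; the hindered pivaloyl carbonyl is not attacked.

Step 8
Reactants: 14 (R)-4-benzyl-3-[4-(tert-butoxy)-4-oxobutanoyl]oxazolidin-2-one; 10 5-(bromomethyl)-3-methoxy-2-(trimethylsilyl)phenyl trifluoromethanesulfonate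
Product: 15 tert-butyl (3R)-4-[(4R)-4-benzyl-2-oxooxazolidin-3-yl]-3-{[3-methoxy-5-(trifluoromethanesulfonyloxy)-4-(trimethylsilyl)phenyl]methyl}-4-oxobutanoate
Conditions: NaN(SiMe3)2, THF, −78 °C; then 10, −78 to −40 °C
Reagents that add atoms: none
Why: In this Evans alkylation the imide (more acidic than the tert-butyl ester) forms the chelated Z sodium enolate and the benzylic bromide approaches the face opposite the auxiliary benzyl group, which with the (R)-auxiliary should set the new centre as (R).

Step 9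
Reactants: 15 tert-butyl (3R)-4-[(4R)-4-benzyl-2-oxooxazolidin-3-yl]-3-{[3-methoxy-5-(trifluoromethanesulfonyloxy)-4-(trimethylsilyl)phenyl]methyl}-4-oxobutanoate
Product: 17 (4R)-4-{[3-methoxy-5-(trifluoromethanesulfonyloxy)-4-(trimethylsilyl)phenyl]methyl}dihydrofuran-2(3H)-one, via hydroxy ester 16 (not isolated)
Conditions: LiBH4, MeOH (1 equiv), THF, 0 °C; then TsOH·H2O (cat.), toluene, rt to 50 °C
Reagents that add atoms: none
Why: LiBH4 cleaves the activated imide carbonyl reductively while the tert-butyl ester stays, and acid-catalysed lactonization of the γ-hydroxy tert-butyl ester closes the lactone (5-exo-trig at the ester carbonyl) without touching the stereocentre.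

Step 10
Reactants: 18 4-(benzyloxy)-3-methoxybenzaldehyde (O-benzylvanillin)
Product: 19 [4-(benzyloxy)-3-methoxyphenyl]methanol
Conditions: NaBH4, MeOH, 0 °C
Reagents that add atoms: none
Why: Simple borohydride reduction of an aromatic aldehyde.

Step 11
Reactants: 19 [4-(benzyloxy)-3-methoxyphenyl]methanol
Product: 20 1-(benzyloxy)-4-(bromomethyl)-2-methoxybenzene
Conditions: PBr3, Et2O, 0 °C
Reagents that add atoms: phosphorus tribromide, BrP(Br)Br
Why: PBr3 bromination of an electron-rich benzylic alcohol is rapid at 0 °C; the bromide is used directly.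

Step 12
Reactants: 17 (4R)-4-{[3-methoxy-5-(trifluoromethanesulfonyloxy)-4-(trimethylsilyl)phenyl]methyl}dihydrofuran-2(3H)-one; 20 1-(benzyloxy)-4-(bromomethyl)-2-methoxybenzene
Product: 21 (3R,4R)-3-{[4-(benzyloxy)-3-methoxyphenyl]methyl}-4-{[3-methoxy-5-(trifluoromethanesulfonyloxy)-4-(trimethylsilyl)phenyl]methyl}dihydrofuran-2(3H)-one
Conditions: LiN(SiMe3)2, THF, −78 °C; then 20, THF/DMPU, −78 to −40 °C
Reagents that add atoms: none
Why: Alkylation of the lactone lithium enolate takes place anti to the β-benzyl substituent, the standard entry to trans-dibenzylbutyrolactones, and should set C3 as (R); the silyl triflate is inert to the amide base at −78 °C.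

Step 13
Reactants: 21 (3R,4R)-3-{[4-(benzyloxy)-3-methoxyphenyl]methyl}-4-{[3-methoxy-5-(trifluoromethanesulfonyloxy)-4-(trimethylsilyl)phenyl]methyl}dihydrofuran-2(3H)-one; 22 methyl acetoacetate
Product: 25 methyl 2-{2-acetyl-5-[((3R,4R)-4-{[4-(benzyloxy)-3-methoxyphenyl]methyl}-5-oxotetrahydrofuran-3-yl)methyl]-3-methoxyphenyl}acetate, via aryne 23 (not isolated), via benzocyclobutenoxide 24 (not isolated)
Conditions: CsF (3 equiv), 22 (2 equiv), MeCN, 80 °C
Reagents that add atoms: none
Why: Fluoride attacks silicon in 21 and triflate leaves from the neighbouring carbon, giving aryne 23 with its triple bond between C4 and C5 of ring B; the cesium enolate of 22 adds through carbon to C5, the C4 aryl anion closes onto the ketone carbonyl to benzocyclobutenoxide 24, and fragmentation of this strained alkoxide leaves acetyl on C4 and CH2CO2Me on C5. This is the aryne acyl-alkylation of β-ketoesters (formal insertion into the C–C σ bond), known for simple 3-methoxyarynes and here applied to a lactone-bearing aryne. The only ring closed is the transient cyclobutene (4-exo-trig), which opens again, so no ring and no stereocentre is added; the two sp3 centres of 24 vanish on fragmentation. The step needs regioselectivity across the aryne, which the C3 methoxy group secures: it is inductively withdrawing and distorts the aryne so that the nucleophile attacks the distal C5 and negative charge develops at C4 beside oxygen. It also needs chemoselectivity, which rests on the β-ketoester being far more acidic than the lactone α-CH, so it is the only carbon acid engaged by CsF; reversible deprotonation of the lactone would only return the favoured trans arrangement. An excess of 22 should keep the short-lived aryne from being captured by the product enolate.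

Step 14
Reactants: 25 methyl 2-{2-acetyl-5-[((3R,4R)-4-{[4-(benzyloxy)-3-methoxyphenyl]methyl}-5-oxotetrahydrofuran-3-yl)methyl]-3-methoxyphenyl}acetate
Product: 26 methyl 2-{2-acetoxy-5-[((3R,4R)-4-{[4-(benzyloxy)-3-methoxyphenyl]methyl}-5-oxotetrahydrofuran-3-yl)methyl]-3-methoxyphenyl}acetate
Conditions: m-CPBA, TFA (cat.), CH2Cl2, 0 °C to rt
Reagents that add atoms: m-chloroperoxybenzoic acid, OOC(=O)c1cccc(Cl)c1
Why: In the Baeyer–Villiger oxidation of this twisted di-ortho-substituted aryl methyl ketone the electron-rich o-methoxyaryl group migrates in preference to methyl, turning the C4 acetyl into the C4 acetate; lactone, ester and benzyl ether are inert to the peracid.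

Step 15
Reactants: 26 methyl 2-{2-acetoxy-5-[((3R,4R)-4-{[4-(benzyloxy)-3-methoxyphenyl]methyl}-5-oxotetrahydrofuran-3-yl)methyl]-3-methoxyphenyl}acetate
Product: 28 methyl 2-{2-(benzyloxy)-5-[((3R,4R)-4-{[4-(benzyloxy)-3-methoxyphenyl]methyl}-5-oxotetrahydrofuran-3-yl)methyl]-3-methoxyphenyl}acetate, via phenol 27 (not isolated)
Conditions: K2CO3, MeOH, 0 °C to rt; then BnBr, DMF, rt
Reagents that add atoms: benzyl bromide, BrCc1ccccc1
Why: Methanolysis of the aryl acetate in basic methanol keeps the o-hydroxyarylacetate open as its methyl ester (a benzofuranone would be re-opened by methoxide), and Williamson benzylation of the phenoxide in the same flask masks the C4 oxygen; the trans lactone is the thermodynamic arrangement and should be unchanged.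

Step 16
Reactants: 28 methyl 2-{2-(benzyloxy)-5-[((3R,4R)-4-{[4-(benzyloxy)-3-methoxyphenyl]methyl}-5-oxotetrahydrofuran-3-yl)methyl]-3-methoxyphenyl}acetate; 18 4-(benzyloxy)-3-methoxybenzaldehyde
Product: 29 methyl (2S,3R)-2-{2-(benzyloxy)-5-[((3R,4R)-4-{[4-(benzyloxy)-3-methoxyphenyl]methyl}-5-oxotetrahydrofuran-3-yl)methyl]-3-methoxyphenyl}-3-[4-(benzyloxy)-3-methoxyphenyl]-3-hydroxypropanoate
Conditions: (−)-Ipc2BOTf, Et3N, CH2Cl2, −78 °C; then 18, −78 °C; H2O2, pH 7 buffer, MeOH, 0 °C
Reagents that add atoms: none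
Why: Soft enolization of the arylacetate (benzylic and more acidic than the α-branched lactone CH) with the bulky chiral dialkylboron triflate gives the E(O) boron enolate, whose chair Zimmerman–Traxler transition state delivers the anti aldol, while the isopinocampheyl ligands select the aldehyde face and so set both new centres (2S,3R) under reagent control (boron-mediated asymmetric anti aldol of arylacetate esters).

Step 17
Reactants: 29 methyl (2S,3R)-2-{2-(benzyloxy)-5-[((3R,4R)-4-{[4-(benzyloxy)-3-methoxyphenyl]methyl}-5-oxotetrahydrofuran-3-yl)methyl]-3-methoxyphenyl}-3-[4-(benzyloxy)-3-methoxyphenyl]-3-hydroxypropanoate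
Product: 30 (3R,4R)-3-{[4-(benzyloxy)-3-methoxyphenyl]methyl}-4-({4-(benzyloxy)-3-[(1R,2R)-1-(4-(benzyloxy)-3-methoxyphenyl)-1,3-dihydroxypropan-2-yl]-5-methoxyphenyl}methyl)dihydrofuran-2(3H)-one
Conditions: NaBH4, THF/MeOH, 0 °C to rt
Reagents that add atoms: none
Why: The neighbouring hydroxyl binds boron and delivers hydride intramolecularly to the β-hydroxy ester (hydroxyl-assisted borohydride reduction), whereas the hindered trans-disubstituted γ-lactone has no such assistance and should survive; the descriptor at the aryl-bearing carbon changes from S to R only through the priority change.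

Step 18
Reactants: 30 (3R,4R)-3-{[4-(benzyloxy)-3-methoxyphenyl]methyl}-4-({4-(benzyloxy)-3-[(1R,2R)-1-(4-(benzyloxy)-3-methoxyphenyl)-1,3-dihydroxypropan-2-yl]-5-methoxyphenyl}methyl)dihydrofuran-2(3H)-one
Product: 31 (3R,4R)-4-({4-hydroxy-3-[(1R,2R)-1,3-dihydroxy-1-(4-hydroxy-3-methoxyphenyl)propan-2-yl]-5-methoxyphenyl}methyl)-3-[(4-hydroxy-3-methoxyphenyl)methyl]dihydrofuran-2(3H)-one (CNP0109231.2)
Conditions: H2 (1 atm), Pd/C, EtOAc/EtOH, rt
Reagents that add atoms: none
Why: Catalytic hydrogenolysis removes the three aryl benzyl ethers under neutral conditions at ambient pressure, under which the secondary benzylic alcohol should be retained if the reaction is stopped at full debenzylation.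

**Compound list**

1 | 3-hydroxy-5-methoxybenzaldehyde | COc1cc(O)cc(C=O)c1 | starting material
2 | 3-formyl-5-methoxyphenyl N-isopropylcarbamate | COc1cc(C=O)cc(OC(=O)NC(C)C)c1 | intermediate
3 | 3-(hydroxymethyl)-5-methoxyphenyl N-isopropylcarbamate | COc1cc(CO)cc(OC(=O)NC(C)C)c1 | intermediate
4 | 3-{[(tert-butyldimethylsilyl)oxy]methyl}-5-methoxyphenyl N-(tert-butyldimethylsilyl)-N-isopropylcarbamate | COc1cc(CO[Si](C)(C)C(C)(C)C)cc(OC(=O)N(C(C)C)[Si](C)(C)C(C)(C)C)c1 | intermediate
5 | 5-{[(tert-butyldimethylsilyl)oxy]methyl}-3-methoxy-2-(trimethylsilyl)phenyl N-(tert-butyldimethylsilyl)-N-isopropylcarbamate | COc1cc(CO[Si](C)(C)C(C)(C)C)cc(OC(=O)N(C(C)C)[Si](C)(C)C(C)(C)C)c1[Si](C)(C)C | intermediate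
6 | 5-{[(tert-butyldimethylsilyl)oxy]methyl}-3-methoxy-2-(trimethylsilyl)phenyl N-isopropylcarbamate | COc1cc(CO[Si](C)(C)C(C)(C)C)cc(OC(=O)NC(C)C)c1[Si](C)(C)C | intermediate
7 | 5-{[(tert-butyldimethylsilyl)oxy]methyl}-3-methoxy-2-(trimethylsilyl)phenol | COc1cc(CO[Si](C)(C)C(C)(C)C)cc(O)c1[Si](C)(C)C | intermediate
8 | 5-{[(tert-butyldimethylsilyl)oxy]methyl}-3-methoxy-2-(trimethylsilyl)phenyl trifluoromethanesulfonate | COc1cc(CO[Si](C)(C)C(C)(C)C)cc(OS(=O)(=O)C(F)(F)F)c1[Si](C)(C)C | intermediate
9 | 5-(hydroxymethyl)-3-methoxy-2-(trimethylsilyl)phenyl trifluoromethanesulfonate | COc1cc(CO)cc(OS(=O)(=O)C(F)(F)F)c1[Si](C)(C)C | intermediate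
10 | 5-(bromomethyl)-3-methoxy-2-(trimethylsilyl)phenyl trifluoromethanesulfonate | COc1cc(CBr)cc(OS(=O)(=O)C(F)(F)F)c1[Si](C)(C)C | intermediate
11 | 4-(tert-butoxy)-4-oxobutanoic acid | CC(C)(C)OC(=O)CCC(=O)O | starting material
12 | (R)-4-benzyloxazolidin-2-one | O=C1N[C@H](Cc2ccccc2)CO1 | starting material
13 | 4-(tert-butoxy)-4-oxobutanoic pivalic anhydride | CC(C)(C)OC(=O)CCC(=O)OC(=O)C(C)(C)C | intermediate
14 | (R)-4-benzyl-3-[4-(tert-butoxy)-4-oxobutanoyl]oxazolidin-2-one | CC(C)(C)OC(=O)CCC(=O)N1[C@H](Cc2ccccc2)COC1=O | intermediate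
15 | tert-butyl (3R)-4-[(4R)-4-benzyl-2-oxooxazolidin-3-yl]-3-{[3-methoxy-5-(trifluoromethanesulfonyloxy)-4-(trimethylsilyl)phenyl]methyl}-4-oxobutanoate | CC(C)(C)OC(=O)C[C@@H](Cc1cc(OC)c([Si](C)(C)C)c(OS(=O)(=O)C(F)(F)F)c1)C(=O)N1[C@H](Cc2ccccc2)COC1=O | intermediate
16 | tert-butyl (3R)-4-hydroxy-3-{[3-methoxy-5-(trifluoromethanesulfonyloxy)-4-(trimethylsilyl)phenyl]methyl}butanoate | CC(C)(C)OC(=O)C[C@@H](Cc1cc(OC)c([Si](C)(C)C)c(OS(=O)(=O)C(F)(F)F)c1)CO | intermediate
17 | (4R)-4-{[3-methoxy-5-(trifluoromethanesulfonyloxy)-4-(trimethylsilyl)phenyl]methyl}dihydrofuran-2(3H)-one | O=C1C[C@@H](Cc2cc(OC)c([Si](C)(C)C)c(OS(=O)(=O)C(F)(F)F)c2)CO1 | intermediate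
18 | 4-(benzyloxy)-3-methoxybenzaldehyde | COc1cc(C=O)ccc1OCc1ccccc1 | starting material
19 | [4-(benzyloxy)-3-methoxyphenyl]methanol | COc1cc(CO)ccc1OCc1ccccc1 | intermediate
20 | 1-(benzyloxy)-4-(bromomethyl)-2-methoxybenzene | COc1cc(CBr)ccc1OCc1ccccc1 | intermediate
21 | (3R,4R)-lactone with ring B as 3-methoxy-4-(trimethylsilyl)-5-(triflyloxy)phenyl and ring A O-benzylated (key-step precursor) | COc1cc(C[C@H]2C(=O)OC[C@@H]2Cc2cc(OC)c([Si](C)(C)C)c(OS(=O)(=O)C(F)(F)F)c2)ccc1OCc1ccccc1 | intermediate
22 | methyl acetoacetate | CC(=O)CC(=O)OC | starting material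
23 | (3R,4R)-lactone with ring B as the C4≡C5 aryne | COc1cc(C[C@H]2C(=O)OC[C@@H]2CC2=CC#CC(OC)=C2)ccc1OCc1ccccc1 | intermediate
24 | cesium benzocyclobutenoxide (C4–C(CH3)(O−)–CH(CO2Me)–C5 four-membered ring fused to ring B) | COc1cc(C[C@H]2C(=O)OC[C@@H]2Cc2cc(OC)c3c(c2)C(C(=O)OC)C3(C)[O-])ccc1OCc1ccccc1.[Cs+] | intermediate
25 | methyl 2-{2-acetyl-5-[((3R,4R)-4-{[4-(benzyloxy)-3-methoxyphenyl]methyl}-5-oxotetrahydrofuran-3-yl)methyl]-3-methoxyphenyl}acetate | COc1cc(C[C@H]2C(=O)OC[C@@H]2Cc2cc(OC)c(C(C)=O)c(CC(=O)OC)c2)ccc1OCc1ccccc1 | intermediate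
26 | methyl 2-{2-acetoxy-5-[((3R,4R)-4-{[4-(benzyloxy)-3-methoxyphenyl]methyl}-5-oxotetrahydrofuran-3-yl)methyl]-3-methoxyphenyl}acetate | COc1cc(C[C@H]2C(=O)OC[C@@H]2Cc2cc(OC)c(OC(C)=O)c(CC(=O)OC)c2)ccc1OCc1ccccc1 | intermediate
27 | methyl 2-{2-hydroxy-5-[((3R,4R)-4-{[4-(benzyloxy)-3-methoxyphenyl]methyl}-5-oxotetrahydrofuran-3-yl)methyl]-3-methoxyphenyl}acetate | COc1cc(C[C@H]2C(=O)OC[C@@H]2Cc2cc(OC)c(O)c(CC(=O)OC)c2)ccc1OCc1ccccc1 | intermediate
28 | methyl 2-{2-(benzyloxy)-5-[((3R,4R)-4-{[4-(benzyloxy)-3-methoxyphenyl]methyl}-5-oxotetrahydrofuran-3-yl)methyl]-3-methoxyphenyl}acetate | COc1cc(C[C@H]2C(=O)OC[C@@H]2Cc2cc(OC)c(OCc3ccccc3)c(CC(=O)OC)c2)ccc1OCc1ccccc1 | intermediate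
29 | methyl (2S,3R)-anti-aldol adduct of 28 with 18 | COc1cc(C[C@H]2C(=O)OC[C@@H]2Cc2cc(OC)c(OCc3ccccc3)c([C@H](C(=O)OC)[C@@H](O)c3ccc(OCc4ccccc4)c(OC)c3)c2)ccc1OCc1ccccc1 | intermediate
30 | tri-O-benzyl ether of the target, (1R,2R)-1,3-diol side chain on ring B C5 | COc1cc(C[C@H]2C(=O)OC[C@@H]2Cc2cc(OC)c(OCc3ccccc3)c([C@H](CO)[C@@H](O)c3ccc(OCc4ccccc4)c(OC)c3)c2)ccc1OCc1ccccc1 | intermediate
31 | CNP0109231.2 | COc1cc(C[C@H]2C(=O)OC[C@@H]2Cc2cc(OC)c(O)c([C@H](CO)[C@@H](O)c3ccc(O)c(OC)c3)c2)ccc1O | target

**Step count**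

Total: 18 steps. Longest linear sequence: 15 steps (1 to 31 through steps 1–6, 8, 9 and 12–18).

**Steps most likely to fail**

1. Step 13. The aryne may be consumed by oligomerization or by simple α-arylation without fragmentation before the acetoacetate enolate inserts, or hot fluoride may degrade the lactone-bearing substrate.
Fallback (sets out from 14 and 20, returns at 28): the aryne is given up and the C5 carbon is brought in by cross-coupling. Purchased 5-bromovanillin is O-benzylated (BnBr, K2CO3, DMF) to 4-(benzyloxy)-3-bromo-5-methoxybenzaldehyde F1, reduced (NaBH4, MeOH) to [4-(benzyloxy)-3-bromo-5-methoxyphenyl]methanol F2 and brominated (PBr3) to 2-(benzyloxy)-1-bromo-5-(bromomethyl)-3-methoxybenzene F3. Alkylation of the sodium enolate of 14 with F3 should give the (R)-configured bromoaryl imide F4. LiBH4 reduction gives the hydroxy tert-butyl ester F5, and catalytic TsOH closes it to the (R)-β-benzyl lactone F6. Trans α-benzylation with 20 (LiN(SiMe3)2, THF, −78 °C) gives the bromoaryl trans lactone F7. Negishi-type coupling of F7 with the Reformatsky reagent BrZnCH2CO2Me (Pd(dba)2, XPhos, THF, 60 °C) then installs the acetate arm and gives 28.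

2. Step 16. Facial selectivity of the chiral boron enolate may be poor, the anti preference may erode, or the lactone may be enolized in competition.
Fallback (sets out from 28 and 18, returns at 29): reagent control is replaced by separation. The achiral anti-selective boron aldol (Chx2BOTf, Et3N, CH2Cl2, −78 °C) should give 29 together with its (2R,3S) anti diastereomer F8; because the lactone centres are fixed the two are diastereomers and are separated by preparative HPLC, and 29 goes on to step 17.

3. Step 17. The lactone may be over-reduced, or the β-hydroxy ester may undergo retro-aldol cleavage or epimerization under the basic borohydride medium.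
Fallback (sets out from 29, returns at 30): the ester is reduced at the acid oxidation level. Saponification (LiOH, THF/H2O, 0 °C) opens both esters to the ring-opened dicarboxylic acid F9 (not isolated), which recloses the γ-lactone on acidification to pH 2 and gives the β-hydroxy acid F10. BH3·SMe2 (THF, 0 °C) reduces the carboxylic acid in preference to the lactone and gives 30.

**Further compounds**

F1 | step 13 | 4-(benzyloxy)-3-bromo-5-methoxybenzaldehyde | COc1cc(C=O)cc(Br)c1OCc1ccccc1
F2 | step 13 | [4-(benzyloxy)-3-bromo-5-methoxyphenyl]methanol | COc1cc(CO)cc(Br)c1OCc1ccccc1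
F3 | step 13 | 2-(benzyloxy)-1-bromo-5-(bromomethyl)-3-methoxybenzene | COc1cc(CBr)cc(Br)c1OCc1ccccc1
F4 | step 13 | tert-butyl (3R)-4-[(4R)-4-benzyl-2-oxooxazolidin-3-yl]-3-{[4-(benzyloxy)-3-bromo-5-methoxyphenyl]methyl}-4-oxobutanoate | CC(C)(C)OC(=O)C[C@@H](Cc1cc(OC)c(OCc2ccccc2)c(Br)c1)C(=O)N1[C@H](Cc2ccccc2)COC1=O
F5 | step 13 | tert-butyl (3R)-3-{[4-(benzyloxy)-3-bromo-5-methoxyphenyl]methyl}-4-hydroxybutanoate | CC(C)(C)OC(=O)C[C@@H](Cc1cc(OC)c(OCc2ccccc2)c(Br)c1)CO
F6 | step 13 | (4R)-4-{[4-(benzyloxy)-3-bromo-5-methoxyphenyl]methyl}dihydrofuran-2(3H)-one | O=C1C[C@@H](Cc2cc(OC)c(OCc3ccccc3)c(Br)c2)CO1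
F7 | step 13 | (3R,4R)-4-{[4-(benzyloxy)-3-bromo-5-methoxyphenyl]methyl}-3-{[4-(benzyloxy)-3-methoxyphenyl]methyl}dihydrofuran-2(3H)-one | COc1cc(C[C@H]2C(=O)OC[C@@H]2Cc2cc(OC)c(OCc3ccccc3)c(Br)c2)ccc1OCc1ccccc1
F8 | step 16 | methyl (2R,3S)-anti-aldol diastereomer of 29 | COc1cc(C[C@H]2C(=O)OC[C@@H]2Cc2cc(OC)c(OCc3ccccc3)c([C@@H](C(=O)OC)[C@H](O)c3ccc(OCc4ccccc4)c(OC)c3)c2)ccc1OCc1ccccc1
F9 | step 17 | ring-opened dicarboxylic acid from 29 (lactone and methyl ester both hydrolysed) | COc1cc(C[C@H]([C@H](CO)Cc2cc(OC)c(OCc3ccccc3)c([C@H](C(=O)O)[C@@H](O)c3ccc(OCc4ccccc4)c(OC)c3)c2)C(=O)O)ccc1OCc1ccccc1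
F10 | step 17 | (2S,3R)-β-hydroxy acid corresponding to 29 with the lactone intact | COc1cc(C[C@H]2C(=O)OC[C@@H]2Cc2cc(OC)c(OCc3ccccc3)c([C@H](C(=O)O)[C@@H](O)c3ccc(OCc4ccccc4)c(OC)c3)c2)ccc1OCc1ccccc1
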